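Ring A of the chromene (C4a, C5, C6, C7, C8, C8a) is built rather than substituted. Its C4a–C8a(O)–C8 segment, with the prenyl chain on C8, is the intact carbon–oxygen framework of 6-methylhept-5-en-2-one. C5–C6–C7 with its two phenolic oxygens is a malonyl unit. One operation, a twofold C-acylation of the ketone's silyl enol ether by malonyl dichloride, forms C4a–C5 and C7–C8 and should deliver 2-prenylphloroglucinol with the prenyl group already in place. The precursor is the kinetic enol ether, carried as its tert-butyldimethylsilyl ether so that the oxygen stays capped during ring closure. Acid-free C-benzoylation, para-selective propargylation and a Claisen cascade finish the target.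

Key step: step 2

Remark: atom labels (C4a to C8a) are those of the 2H-chromene in the target; the silyl group on the enol ether is treated as a freely chosen protecting group and does not alter the precursor skeleton.

Step 1
Reactants: 1 6-methylhept-5-en-2-one
Product: 3 tert-butyldimethyl[(6-methylhepta-1,5-dien-2-yl)oxy]silane, via lithium enolate 2 (not isolated)
Conditions: LiN(iPr)2 (1.1 equiv), THF, −78 °C; then TBSCl, DMPU, −78 → 0 °C
Reagents that add atoms: tert-butyl(chloro)dimethylsilane (TBSCl), CC(C)(C)[Si](C)(C)Cl
Why: Kinetic deprotonation of a methyl ketone by the hindered lithium amide takes place at the methyl group and the enolate is O-silylated by the chlorosilane in the presence of DMPU (kinetic enolate trapping); a trace of the internal enol ether would converge on the same arene in step 2.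

Step 2
Reactants: 3 tert-butyldimethyl[(6-methylhepta-1,5-dien-2-yl)oxy]silane; 4 malonyl dichloride
Product: 7 2-(3-methylbut-2-en-1-yl)benzene-1,3,5-triol, via silyloxy oxodienoyl chloride 5 (not isolated), via monosilyl ether 6 (not isolated)
Conditions: Et2O, −78 → −20 °C, 24 h; then aq. KOH, BnEt3NCl (cat.), 0 → 20 °C, argon; mildly acidic work-up
Reagents that add atoms: none
Why: The terminal carbon of the enol ether (the future C4a) attacks one acyl chloride of 4 and forms C4a–C5, giving the silyl-capped diketo acyl chloride 5; acid-mediated shift of the enol ether double bond towards the prenyl-bearing carbon (C8) then lets that carbon attack the second acyl chloride and form C7–C8. This second acylation closes ring A in a 6-(enolendo)-exo-trig mode, and the silyloxy dienone so formed tautomerises to the aromatic monosilyl ether 6, which the aqueous KOH quench cleaves to 7. The closest known reaction type is the Effenberger annulation of ketone enol ethers with malonyl dichloride, which turns open-chain ketone enol ethers into alkylphloroglucinols and cyclic ones into bicyclo[3.3.1]nonanetriones. No stereocentre is formed. The selectivity needed is carbon over oxygen attack in the ring-closing acylation: the oxygen on C8a is kept capped by a bulky silyl group that chloride should remove only slowly, which disfavours lactonisation to the 4-hydroxy-2-pyrone, and aromatisation makes the carbon closure irreversible. Ether as a weakly basic solvent, the low temperature and the direct basic quench keep the liberated HCl from adding to the prenyl alkene or closing a chroman.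

Step 3
Reactants: 7 2-(3-methylbut-2-en-1-yl)benzene-1,3,5-triol; 8 benzoyl chloride
Product: 10 phenyl[2,4,6-trihydroxy-3-(3-methylbut-2-en-1-yl)phenyl]methanone, via magnesium phenolate 9 (not isolated)
Conditions: EtMgBr (3.0 equiv), Et2O, 0 °C; solvent switch to toluene; 8 (1.0 equiv), 20 → 60 °C; aq. NH4Cl work-up
Reagents that add atoms: none
Why: In a non-coordinating solvent the bromomagnesium phenolate binds the acyl chloride at magnesium and delivers it to the ring carbon ortho to oxygen (metal-template ortho-acylation, a Friedel–Crafts-type C-acylation that needs no Lewis or Brønsted acid); the two free ring carbons of 7 are equivalent by symmetry, and the chloride ends on magnesium and not as HCl, so the acid-sensitive ortho-prenylphenol unit should survive.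

Step 4
Reactants: 10 phenyl[2,4,6-trihydroxy-3-(3-methylbut-2-en-1-yl)phenyl]methanone; 11 3-chloro-3-methylbut-1-yne
Product: 12 {2,6-dihydroxy-3-(3-methylbut-2-en-1-yl)-4-[(2-methylbut-3-yn-2-yl)oxy]phenyl}(phenyl)methanone
Conditions: K2CO3 (1.1 equiv), KI (cat.), CuI (cat.), acetone, 50 °C
Reagents that add atoms: none
Why: The hydroxyl para to the benzoyl group is the only one not tied up in a hydrogen bond to the ketone and is the most acidic, so one equivalent of carbonate ionises it selectively and copper-assisted substitution of the tertiary propargylic chloride gives the aryl 1,1-dimethylpropargyl ether (Williamson-type phenol O-alkylation).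

Step 5
Reactants: 12 {2,6-dihydroxy-3-(3-methylbut-2-en-1-yl)-4-[(2-methylbut-3-yn-2-yl)oxy]phenyl}(phenyl)methanone
Product: 16 [5,7-dihydroxy-2,2-dimethyl-8-(3-methylbut-2-en-1-yl)-2H-chromen-6-yl](phenyl)methanone, via Claisen dienone 13 (not isolated), via allenylphenol 14 (not isolated), via quinone methide 15 (not isolated)
Conditions: o-xylene, 140 °C, argon
Reagents that add atoms: none
Why: An aromatic propargyl Claisen rearrangement moves the side chain to the only unsubstituted ortho carbon (C4a), the dienone enolises, a [1,5]-hydrogen shift from the freed C8a hydroxyl gives the ortho-quinone methide and oxa-6π electrocyclisation closes the pyran ring; the C5 hydroxyl is held by its hydrogen bond to the benzoyl group and should stay out of the closure, and the achiral target has no stereocentre to set.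

Compound list
1 | 6-methylhept-5-en-2-one | CC(C)=CCCC(C)=O | starting material
2 | lithium 6-methylhepta-1,5-dien-2-olate | C=C(O[Li])CCC=C(C)C | intermediate
3 | tert-butyldimethyl[(6-methylhepta-1,5-dien-2-yl)oxy]silane | CC(C)=CCCC(=C)O[Si](C)(C)C(C)(C)C | intermediate
4 | malonyl dichloride (propanedioyl dichloride) | O=C(Cl)CC(=O)Cl | starting material
5 | 5-{[tert-butyl(dimethyl)silyl]oxy}-9-methyl-3-oxodeca-4,8-dienoyl chloride (C4=C5 geometry not fixed) | O=C(Cl)CC(=O)C=C(O[Si](C)(C)C(C)(C)C)CCC=C(C)C | intermediate
6 | 5-{[tert-butyl(dimethyl)silyl]oxy}-4-(3-methylbut-2-en-1-yl)benzene-1,3-diol | CC(C)=CCc1c(O[Si](C)(C)C(C)(C)C)cc(O)cc1O | intermediate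
7 | 2-(3-methylbut-2-en-1-yl)benzene-1,3,5-triol | CC(C)=CCc1c(O)cc(O)cc1O | intermediate
8 | benzoyl chloride | O=C(Cl)c1ccccc1 | starting material
9 | tris(bromomagnesium) 2-(3-methylbut-2-en-1-yl)benzene-1,3,5-triolate | CC(C)=CCc1c(O[Mg]Br)cc(O[Mg]Br)cc1O[Mg]Br | intermediate
10 | phenyl[2,4,6-trihydroxy-3-(3-methylbut-2-en-1-yl)phenyl]methanone | CC(C)=CCc1c(O)c(C(=O)c2ccccc2)c(O)cc1O | intermediate
11 | 3-chloro-3-methylbut-1-yne | C#CC(C)(C)Cl | starting material
12 | {2,6-dihydroxy-3-(3-methylbut-2-en-1-yl)-4-[(2-methylbut-3-yn-2-yl)oxy]phenyl}(phenyl)methanone | CC(C)=CCc1c(O)c(C(=O)c2ccccc2)c(O)cc1OC(C)(C)C#C | intermediate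
13 | 4-benzoyl-3,5-dihydroxy-2-(3-methylbut-2-en-1-yl)-6-(3-methylbuta-1,2-dien-1-yl)cyclohexa-2,4-dien-1-one (racemic at C6) | CC(C)=CCC1=C(O)C(C(=O)c2ccccc2)=C(O)C(C=C=C(C)C)C1=O | intermediate
14 | [2,4,6-trihydroxy-3-(3-methylbut-2-en-1-yl)-5-(3-methylbuta-1,2-dien-1-yl)phenyl](phenyl)methanone | CC(C)=CCc1c(O)c(C(=O)c2ccccc2)c(O)c(C=C=C(C)C)c1O | intermediate
15 | (6Z)-4-benzoyl-3,5-dihydroxy-6-(3-methylbut-2-en-1-ylidene)-2-(3-methylbut-2-en-1-yl)cyclohexa-2,4-dien-1-one | CC(C)=CCC1=C(O)C(C(=O)c2ccccc2)=C(O)/C(=C/C=C(C)C)C1=O | intermediate
16 | [5,7-dihydroxy-2,2-dimethyl-8-(3-methylbut-2-en-1-yl)-2H-chromen-6-yl](phenyl)methanone | CC(C)=CCc1c(O)c(C(=O)c2ccccc2)c(O)c2c1OC(C)(C)C=C2 | target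

Total step count: 5
Longest linear sequence: 5 steps (1 → 3 → 7 → 10 → 12 → 16)

Steps most likely to fail

Step 2 (key step). The ring-closing acylation may run through the enol oxygen instead of C8 once the silyl group is lost early, and liberated HCl may add to the prenyl alkene. The fallback accepts the oxygen closure and re-forms the C7–C8 bond afterwards. It sets out from 3 and 4, which in Et2O at −78 → 20 °C without the basic quench should give 4-hydroxy-6-(4-methylpent-3-en-1-yl)-2H-pyran-2-one F1. Methanolysis of the lactone with Mg(OMe)2 in MeOH at reflux opens it to methyl 9-methyl-3,5-dioxodec-8-enoate F2. Heating F2 with NaOMe in diglyme at about 150 °C with removal of methanol should effect an intramolecular Claisen condensation of C8 onto the ester carbon. Aromatisation of the resulting trione gives the triol, and the fallback returns to the route at 7.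

Step 3. Acyl transfer may go to oxygen instead of carbon, or the poorly soluble tris-phenolate may react sluggishly. The fallback replaces the template acylation by protection and directed ortho-metalation, setting out from 7. Chloromethyl methyl ether with iPr2NEt in CH2Cl2 should give 1,3,5-tris(methoxymethoxy)-2-(3-methylbut-2-en-1-yl)benzene F3. n-BuLi in THF at 0 °C lithiates one of the two equivalent positions between two acetal oxygens to give [2,4,6-tris(methoxymethoxy)-3-(3-methylbut-2-en-1-yl)phenyl]lithium F4. Adding this to benzoyl chloride 8 at −78 °C gives phenyl[2,4,6-tris(methoxymethoxy)-3-(3-methylbut-2-en-1-yl)phenyl]methanone F5. Acetal exchange with catalytic p-TsOH·H2O in MeOH at 40 °C removes the three protecting groups, and the fallback returns to the route at 10.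

Step 4. Alkylation may occur at a chelated hydroxyl or at the free ring carbon, or substitution at the tertiary centre next to the hindered phenol may stall. The fallback builds the pyran ring by condensation instead of etherification and rearrangement, setting out from 10. 3-Methylbut-2-enal with catalytic ethylenediammonium diacetate in toluene at 110 °C should add at the free ring carbon to give [2,4,6-trihydroxy-3-(1-hydroxy-3-methylbut-2-en-1-yl)-5-(3-methylbut-2-en-1-yl)phenyl](phenyl)methanone F6. Loss of water gives the quinone methide 15 of the main route, which closes by oxa-6π electrocyclisation, so the fallback returns to the route at 16 without passing through 12. Closure onto the non-chelated oxygen is expected to be preferred, for the reason given in step 5.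

Further compounds
F1 | step 2 | 4-hydroxy-6-(4-methylpent-3-en-1-yl)-2H-pyran-2-one | CC(C)=CCCC1=CC(O)=CC(=O)O1
F2 | step 2 | methyl 9-methyl-3,5-dioxodec-8-enoate | COC(=O)CC(=O)CC(=O)CCC=C(C)C
F3 | step 3 | 1,3,5-tris(methoxymethoxy)-2-(3-methylbut-2-en-1-yl)benzene | CC(C)=CCc1c(OCOC)cc(OCOC)cc1OCOC
F4 | step 3 | [2,4,6-tris(methoxymethoxy)-3-(3-methylbut-2-en-1-yl)phenyl]lithium | CC(C)=CCc1c(OCOC)c([Li])c(OCOC)cc1OCOC
F5 | step 3 | phenyl[2,4,6-tris(methoxymethoxy)-3-(3-methylbut-2-en-1-yl)phenyl]methanone | CC(C)=CCc1c(OCOC)c(C(=O)c2ccccc2)c(OCOC)cc1OCOC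
F6 | step 4 | [2,4,6-trihydroxy-3-(1-hydroxy-3-methylbut-2-en-1-yl)-5-(3-methylbut-2-en-1-yl)phenyl](phenyl)methanone (racemic) | CC(C)=CCc1c(O)c(C(=O)c2ccccc2)c(O)c(C(O)C=C(C)C)c1O
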